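The retrosynthesis traces both allylic acetates to a C15/C17 diester, the C17 ester to a C7=C8 enol triflate of a C8 ketone, and the C11–C16 chain to a Michael/olefination sequence at C9 of that ketone.
The 8-oxo trans-decalin is cut at C5–C10 and at C3–C4, which opens rings B and A to an acyclic (E)-enone (C8=O, C9=C10), a prenyl group (C5=C4) and a (Z)-vinylsilane (C2=C3–Si).
Forward, fragment 1 (C4–C8, from methyl (S)-glycidate) and fragment 2 (C9, C10, C1–C3, from two alkynes) are joined at C8–C9; SnCl4 then closes ring B through C5–C10 and, in the same step, ring A through C3–C4; side chain and C17 follow.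
The enabling feature is that C10 is quaternary and β to C8, the ring B carbon that carries C17: a C8 ketone makes C9=C10 a tertiary electrophile, and C4 with its two methyl groups relays the cation toward C3.
Stereochemistry: a C7 methoxy group (from the glycidate, removed in step 13) chelates tin and selects one chair, fixing C5 and C10; the (E)-enone puts the C10 methyl axial, the chair–chair course gives the trans fusion, and C9 is set by equilibration next to the C8 ketone.

Key step: step 8

Remark: C1–C20 are the customary labdane locants (ring A: C1–C5 and C10; ring B: C5–C10; C17 on C8; C18 and C19 on C4; C20 on C10; side chain C11–C16); β denotes the face of the C10 methyl group.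

Step 1
Reactants: 1 methyl (2S)-oxirane-2-carboxylate; 2 (2-methylprop-1-en-1-yl)magnesium bromide
Product: 3 methyl (2S)-2-hydroxy-5-methylhex-4-enoate
Conditions: CuI (10 mol %), THF, −40 °C; aq NH4Cl
Reagents that add atoms: none
Why: Copper-catalysed Grignard opening of the epoxide at its CH2 terminus (SN2) should install C4–C6 with C18/C19 and leave the future C7 carbinol center of the glycidate untouched.

Step 2
Reactants: 3 methyl (2S)-2-hydroxy-5-methylhex-4-enoate
Product: 4 methyl (2S)-2-methoxy-5-methylhex-4-enoate
Conditions: MeI, Ag2O, MeCN, rt, dark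
Reagents that add atoms: iodomethane, CI
Why: Purdie methylation under non-basic conditions should cap the hydroxyl as a small chelating ether without epimerising the α-stereocenter.

Step 3
Reactants: 4 methyl (2S)-2-methoxy-5-methylhex-4-enoate
Product: 5 (2S)-N,2-dimethoxy-N,5-dimethylhex-4-enamide
Conditions: MeNH(OMe)·HCl, iPrMgCl, THF, −20 °C
Reagents that add atoms: N,O-dimethylhydroxylamine hydrochloride, CNOC.Cl
Why: Aminolysis of the ester by the magnesium amide should give the Weinreb amide, which later stops the alkenyllithium addition at the ketone stage.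

Step 4
Reactants: 6 (3-bromoprop-1-yn-1-yl)trimethylsilane; 7 ethynylmagnesium bromide
Product: 8 trimethyl(penta-1,4-diyn-1-yl)silane
Conditions: CuCl (5 mol %), THF, 0 °C to rt
Reagents that add atoms: none
Why: Copper-catalysed SN2 coupling of an alkynyl Grignard reagent with a propargylic bromide is a standard entry to skipped diynes and assembles C9, C10 and C1–C3.

Step 5
Reactants: 8 trimethyl(penta-1,4-diyn-1-yl)silane
Product: 10 [(4E)-5-iodo-4-methylpent-4-en-1-yn-1-yl]trimethylsilane, via alkenylalane 9 (not isolated)
Conditions: Me3Al, Cp2ZrCl2 (20 mol %), CH2Cl2, 0 °C to rt; then I2, THF, −30 °C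
Reagents that add atoms: trimethylaluminium, C[Al](C)C; iodine, II
Why: Negishi carboalumination should add CH3 (the future C20) and aluminium syn across the terminal alkyne only, and iodinolysis with retention should give the (E)-iodoalkene that fixes the C9=C10 geometry.

Step 6
Reactants: 10 [(4E)-5-iodo-4-methylpent-4-en-1-yn-1-yl]trimethylsilane
Product: 12 [(1Z,4E)-5-iodo-4-methylpenta-1,4-dien-1-yl]trimethylsilane, via alkenylborane 11 (not isolated)
Conditions: (c-C6H11)2BH, THF, 0 °C to rt; then AcOH, 50 °C
Reagents that add atoms: none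
Why: Hydroboration of the silylalkyne places boron on the silicon-bearing carbon by syn addition, and protodeboronation with retention should give the (Z)-alkenylsilane required for an endocyclic ipso closure.

Step 7
Reactants: 12 [(1Z,4E)-5-iodo-4-methylpenta-1,4-dien-1-yl]trimethylsilane; 5 (2S)-N,2-dimethoxy-N,5-dimethylhex-4-enamide
Product: 14 (1Z,4E,7S)-7-methoxy-4,10-dimethyl-1-(trimethylsilyl)undeca-1,4,9-trien-6-one, via alkenyllithium 13 (not isolated)
Conditions: tBuLi (2 equiv), Et2O, −78 °C; then 5, −78 to 0 °C; aq NH4Cl
Reagents that add atoms: none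
Why: Iodine–lithium exchange proceeds with retention of the (E)-geometry and acylation by the Weinreb amide stops at the ketone, so the (E)-enone should form without loss of the C7 configuration.

Step 8
Reactants: 14 (1Z,4E,7S)-7-methoxy-4,10-dimethyl-1-(trimethylsilyl)undeca-1,4,9-trien-6-one
Product: 15 7β-methoxy-11,12,13,14,15,16,17-heptanorlabd-2-en-8-one (trans-fused, 5α-H, 10β-CH3)
Conditions: SnCl4 (1.2 equiv), CH2Cl2, −78 to −40 °C; aq NaHCO3
Reagents that add atoms: none
Why: Proposed new method: SnCl4, chelated between the C8 carbonyl and the C7 methoxy oxygen, turns the (E)-enone into a stannyloxy allyl cation whose tertiary terminus C10 is attacked by C5 of the prenyl double bond, the resulting C4 cation is captured at the silicon-bearing C3 of the (Z)-vinylsilane with loss of Me3SiCl, and the tin enolate is protonated at C9 on work-up; the closest known reaction types are the Lewis-acid-induced conjugate addition of alkenes to enones and the vinylsilane-terminated cation–olefin cyclisation, which have not been combined on an acyclic β,β-disubstituted enone. Ring B closes by a 6-endo attack of C5 on C10 (C8 and C9 lie inside the new ring) and ring A by a 6-endo ipso substitution at C3, both through chairs as in a polyene cyclisation. C10 is set by the (E)-geometry (C1, trans to C8, becomes equatorial and the methyl group axial), and C5 by the chair of ring B with the incipient C4 cation equatorial. The absolute sense comes from C7: its methoxy group must lie in the plane of the five-membered tin chelate and is therefore equatorial, which allows only one of the two mirror-image chairs. The selectivity needed is capture of the C4 cation by C3 before proton loss or hydride shift; the chair holds that cation anti to C9, out of reach of the enolate carbon, and next to the vinylsilane, whose β-silyl effect stabilises the developing charge at C2.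

Step 9
Reactants: 15 7β-methoxy-11,12,13,14,15,16,17-heptanorlabd-2-en-8-one
Product: 16 7β-methoxy-11,12,13,14,15,16,17-heptanorlabdan-8-one
Conditions: H2 (1 atm), Pd/C, EtOAc, rt
Reagents that add atoms: none
Why: Heterogeneous hydrogenation should saturate the only C=C bond (C2=C3) and creates no stereocenter.

Step 10
Reactants: 16 7β-methoxy-11,12,13,14,15,16,17-heptanorlabdan-8-one
Product: 18 trimethylsilyl enol ether of 16 (C8(OSiMe3)=C9), via lithium enolate 17 (not isolated)
Conditions: LiN(iPr)2, THF, −78 °C; then Me3SiCl, Et3N
Reagents that add atoms: chlorotrimethylsilane, C[Si](C)(C)Cl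
Why: Kinetic deprotonation is expected at the C9 methylene and not at the C7 methine that carries the methoxy group, and O-silylation then fixes this regiochemistry as the silyl enol ether.

Step 11
Reactants: 18 trimethylsilyl enol ether of 16; 19 but-3-en-2-one
Product: 20 7β-methoxy-9βH-14,15,17-trinorlabdane-8,13-dione
Conditions: Me3SiOTf (10 mol %), CH2Cl2, −78 °C; then 1 M HCl, THF
Reagents that add atoms: none
Why: Mukaiyama–Michael addition should form C9–C11 with the enone approaching C9 anti to the axial C10 methyl group, which gives the axial 9α side chain that is corrected in the next step.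

Step 12
Reactants: 20 7β-methoxy-9βH-14,15,17-trinorlabdane-8,13-dione
Product: 22 methyl (13E)-7β-methoxy-8-oxo-17-norlabd-13-en-15-oate, via 9α-enoate 21 (not isolated)
Conditions: (MeO)2P(O)CH2CO2Me, NaH, THF, 0 °C to rt; then NaOMe, MeOH, rt
Reagents that add atoms: trimethyl phosphonoacetate, COC(=O)CP(=O)(OC)OC
Why: Horner–Wadsworth–Emmons olefination should attack only the unhindered methyl ketone and favour the (E)-enoate, and methoxide then equilibrates C9 through the C8 enolate to the equatorial 9β side chain (9α-H).

Step 13
Reactants: 22 methyl (13E)-7β-methoxy-8-oxo-17-norlabd-13-en-15-oate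
Product: 23 methyl (13E)-8-oxo-17-norlabd-13-en-15-oate
Conditions: SmI2 (2.5 equiv), THF–MeOH, −78 °C
Reagents that add atoms: none
Why: Samarium diiodide reduces the ketone to its ketyl, which expels the α-methoxy group (reductive cleavage of an α-heterosubstituted ketone), so the helper oxygen at C7 is removed without touching a stereocenter of the target.

Step 14
Reactants: 23 methyl (13E)-8-oxo-17-norlabd-13-en-15-oate
Product: 25 methyl (13E)-8-(trifluoromethylsulfonyloxy)-17-norlabda-7,13-dien-15-oate, via potassium enolate 24 (not isolated)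
Conditions: KN(SiMe3)2, THF, −78 °C; then PhNTf2
Reagents that add atoms: N-phenylbis(trifluoromethanesulfonimide), O=S(=O)(N(c1ccccc1)S(=O)(=O)C(F)(F)F)C(F)(F)F
Why: Kinetic deprotonation at the C7 methylene (C9 is a hindered methine) followed by O-triflation should give the C7=C8 enol triflate and so places the ring B double bond of the target.

Step 15
Reactants: 25 methyl (13E)-8-(trifluoromethylsulfonyloxy)-17-norlabda-7,13-dien-15-oate
Product: 26 dimethyl (13E)-labda-7,13-diene-15,17-dioate
Conditions: Pd(OAc)2 (5 mol %), PPh3, CO (1 atm), MeOH, Et3N, DMF, 60 °C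
Reagents that add atoms: carbon monoxide, [C-]#[O+]; methanol, CO
Why: Palladium-catalysed methoxycarbonylation of the enol triflate (oxidative addition to zerovalent palladium, CO insertion, methanolysis) should introduce C17 at the ester level.

Step 16
Reactants: 26 dimethyl (13E)-labda-7,13-diene-15,17-dioate
Product: 27 (13E)-labda-7,13-diene-15,17-diol
Conditions: iBu2AlH, CH2Cl2, −78 to 0 °C; aq Rochelle salt
Reagents that add atoms: none
Why: 1,2-Hydride reduction of both conjugated esters should stop at the allylic alcohols and leave both double bonds and all stereocenters untouched.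

Step 17
Reactants: 27 (13E)-labda-7,13-diene-15,17-diol
Product: 28 (13E)-labda-7,13-diene-15,17-diyl diacetate
Conditions: Ac2O, pyridine, DMAP (cat.), CH2Cl2, rt
Reagents that add atoms: acetic anhydride, CC(=O)OC(C)=O
Why: Acylation of the two primary allylic alcohols should give the target diacetate.

Compound list
1 | methyl (2S)-oxirane-2-carboxylate | COC(=O)[C@@H]1CO1 | starting material
2 | (2-methylprop-1-en-1-yl)magnesium bromide | CC(C)=C[Mg]Br | starting material
3 | methyl (2S)-2-hydroxy-5-methylhex-4-enoate | CC(C)=CC[C@H](O)C(=O)OC | intermediate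
4 | methyl (2S)-2-methoxy-5-methylhex-4-enoate | CC(C)=CC[C@H](OC)C(=O)OC | intermediate
5 | (2S)-N,2-dimethoxy-N,5-dimethylhex-4-enamide | CC(C)=CC[C@H](OC)C(=O)N(C)OC | intermediate
6 | (3-bromoprop-1-yn-1-yl)trimethylsilane | C[Si](C)(C)C#CCBr | starting material
7 | ethynylmagnesium bromide | C#C[Mg]Br | starting material
8 | trimethyl(penta-1,4-diyn-1-yl)silane | C[Si](C)(C)C#CCC#C | intermediate
9 | dimethyl[(1E)-2-methyl-5-(trimethylsilyl)pent-1-en-4-yn-1-yl]alumane | C[Al](C)/C=C(\C)CC#C[Si](C)(C)C | intermediate (not isolated)
10 | [(4E)-5-iodo-4-methylpent-4-en-1-yn-1-yl]trimethylsilane | I/C=C(\C)CC#C[Si](C)(C)C | intermediate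
11 | dicyclohexyl[(1Z,4E)-5-iodo-4-methyl-1-(trimethylsilyl)penta-1,4-dien-1-yl]borane | I/C=C(\C)C/C=C(\[Si](C)(C)C)B(C1CCCCC1)C1CCCCC1 | intermediate (not isolated)
12 | [(1Z,4E)-5-iodo-4-methylpenta-1,4-dien-1-yl]trimethylsilane | I/C=C(\C)C/C=C\[Si](C)(C)C | intermediate
13 | [(1E,4Z)-2-methyl-5-(trimethylsilyl)penta-1,4-dien-1-yl]lithium | [Li]/C=C(\C)C/C=C\[Si](C)(C)C | intermediate (not isolated)
14 | (1Z,4E,7S)-7-methoxy-4,10-dimethyl-1-(trimethylsilyl)undeca-1,4,9-trien-6-one | CC(C)=CC[C@H](OC)C(=O)/C=C(\C)C/C=C\[Si](C)(C)C | intermediate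
15 | 7β-methoxy-11,12,13,14,15,16,17-heptanorlabd-2-en-8-one (trans-fused, 5α-H, 10β-CH3) | C1C(=O)[C@@H](OC)C[C@H]2C(C)(C)C=CC[C@]12C | intermediate
16 | 7β-methoxy-11,12,13,14,15,16,17-heptanorlabdan-8-one | C1C(=O)[C@@H](OC)C[C@H]2C(C)(C)CCC[C@]12C | intermediate
17 | lithium enolate of 16 (C8(OLi)=C9) | C1=C(O[Li])[C@@H](OC)C[C@H]2C(C)(C)CCC[C@]12C | intermediate (not isolated)
18 | trimethylsilyl enol ether of 16 (C8(OSiMe3)=C9) | C1=C(O[Si](C)(C)C)[C@@H](OC)C[C@H]2C(C)(C)CCC[C@]12C | intermediate
19 | but-3-en-2-one | CC(=O)C=C | starting material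
20 | 7β-methoxy-9βH-14,15,17-trinorlabdane-8,13-dione (9α side chain) | CC(=O)CC[C@@H]1C(=O)[C@@H](OC)C[C@H]2C(C)(C)CCC[C@]12C | intermediate
21 | methyl (13E)-7β-methoxy-8-oxo-9βH-17-norlabd-13-en-15-oate (9α side chain) | COC(=O)/C=C(\C)CC[C@@H]1C(=O)[C@@H](OC)C[C@H]2C(C)(C)CCC[C@]12C | intermediate (not isolated)
22 | methyl (13E)-7β-methoxy-8-oxo-17-norlabd-13-en-15-oate (9α-H) | COC(=O)/C=C(\C)CC[C@H]1C(=O)[C@@H](OC)C[C@H]2C(C)(C)CCC[C@]12C | intermediate
23 | methyl (13E)-8-oxo-17-norlabd-13-en-15-oate | COC(=O)/C=C(\C)CC[C@H]1C(=O)CC[C@H]2C(C)(C)CCC[C@]12C | intermediate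
24 | potassium enolate of 23 (C7=C8–OK) | COC(=O)/C=C(\C)CC[C@H]1C(O[K])=CC[C@H]2C(C)(C)CCC[C@]12C | intermediate (not isolated)
25 | methyl (13E)-8-(trifluoromethylsulfonyloxy)-17-norlabda-7,13-dien-15-oate | COC(=O)/C=C(\C)CC[C@H]1C(OS(=O)(=O)C(F)(F)F)=CC[C@H]2C(C)(C)CCC[C@]12C | intermediate
26 | dimethyl (13E)-labda-7,13-diene-15,17-dioate | COC(=O)/C=C(\C)CC[C@H]1C(C(=O)OC)=CC[C@H]2C(C)(C)CCC[C@]12C | intermediate
27 | (13E)-labda-7,13-diene-15,17-diol | OC/C=C(\C)CC[C@H]1C(CO)=CC[C@H]2C(C)(C)CCC[C@]12C | intermediate
28 | (13E)-labda-7,13-diene-15,17-diyl diacetate | CC(=O)OC/C=C(\C)CC[C@H]1C(COC(C)=O)=CC[C@H]2C(C)(C)CCC[C@]12C | target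

Total step count: 17. Longest linear sequence: 14 steps (steps 1–3 and 7–17, or steps 4–6 and 7–17).

Steps most likely to fail

Step 8. The C4 cation may lose a proton or undergo a hydride shift before the vinylsilane captures it, and facial control may erode if the tin chelate is incomplete. The fallback splits the event into two known reaction types. Setting out from 14, Me2AlCl in CH2Cl2 (Lewis-acid-induced ene-type conjugate addition of the prenyl group to the enone, the aluminate taking up the proton) should give the monocyclic 2-propenyl ketone F1. Formic acid at rt then protonates the 1,1-disubstituted alkene, and the regenerated C4 cation closes ring A on the vinylsilane (vinylsilane-terminated cation–olefin cyclisation), which returns to 15.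

Step 10. Enolisation may take place at C7, or be slow at the hindered C9, so that the side chain would enter at the wrong carbon or not at all. Setting out from 16, NaH and dimethyl carbonate in THF should acylate only the C9 methylene, because only there does a stabilised enolate result, giving the β-keto ester F2. But-3-en-2-one with K2CO3 should give the Michael adduct F3. Krapcho dealkoxycarbonylation (LiCl, wet DMSO, 150 °C) should give the equilibrated diketone F4, and the conditions of step 12 then lead to 22.

Step 13. Reductive loss of the methoxy group may be slow because the equatorial C–O bond overlaps poorly with the ketyl, and reduction of the ketone or the enoate may compete. The fallback keeps the oxygen and turns it into the C17 oxygen. Setting out from 22, Takai–Lombardo methylenation (Zn, CH2Br2, TiCl4) should give the exocyclic alkene F5. Ac2O with catalytic FeCl3 should convert the allylic methyl ether, through the C7–C8–C17 allyl cation, into the primary allylic acetate F6 with the C7=C8 double bond. iBu2AlH then reduces the ester and cleaves the acetate, which comes back to the route at 27.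

Further compounds
F1 | step 8 | (2S)-2-methoxy-5-methyl-4-(prop-1-en-2-yl)-5-[(2Z)-3-(trimethylsilyl)prop-2-en-1-yl]cyclohexan-1-one (7β-OMe, 5α-H, 10β-CH3 in labdane locants) | C1C(=O)[C@@H](OC)C[C@@H](C(C)=C)[C@]1(C)C/C=C\[Si](C)(C)C
F2 | step 10 | methyl 7β-methoxy-8-oxo-12,13,14,15,16,17-hexanorlabdan-11-oate (C9 enolisable) | COC(=O)C1C(=O)[C@@H](OC)C[C@H]2C(C)(C)CCC[C@]12C
F3 | step 10 | 9β-methoxycarbonyl derivative of 20 (3-oxobutyl chain 9α) | COC(=O)[C@@]1(CCC(C)=O)C(=O)[C@@H](OC)C[C@H]2C(C)(C)CCC[C@]12C
F4 | step 10 | 7β-methoxy-14,15,17-trinorlabdane-8,13-dione (9α-H) | CC(=O)CC[C@H]1C(=O)[C@@H](OC)C[C@H]2C(C)(C)CCC[C@]12C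
F5 | step 13 | methyl (13E)-7β-methoxylabda-8(17),13-dien-15-oate | COC(=O)/C=C(\C)CC[C@H]1C(=C)[C@@H](OC)C[C@H]2C(C)(C)CCC[C@]12C
F6 | step 13 | methyl (13E)-17-acetoxylabda-7,13-dien-15-oate | COC(=O)/C=C(\C)CC[C@H]1C(COC(C)=O)=CC[C@H]2C(C)(C)CCC[C@]12C
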